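## Retrosynthetic overview
1. The target comes from its tris-silyl ether. The 2Z enal C7=C2(CH3)-CHO comes from a C7 ketone by isopropenyl addition and a [3,3] chromate transposition, which makes the C1–O bond.
2. C16–C17 is cut to a C16 enal plus an alkenylzinc made from the alkyne of (S)-citronellal. C19 comes from the chiral pool, C16 is set by catalyst control, and the C16–O bond comes from SeO2 oxidation of a prenyl end.
3. C11–C12 and C6–C5 come from conjugate addition of a homoprenyl Grignard reagent anti to C10–OSi, followed by enolate allylation. The allyl group becomes hydroxypropyl (C3–O) by hydroboration/oxidation.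
4. Key step: the C10–O bond is made first, by a stereoconvergent, enantioselective copper-catalysed aerobic gamma-hydroxylation of racemic 3,4-dimethylcyclohexenone. C10 then controls C11 and C6.
5. Rings: the single six-membered ring is bought with the enone, so there is no ring-forming step.

**Atom labels:** C1 = CHO, C2 = its alpha carbon, C3–C5 = hydroxypropyl (C3 bears OH). The ring is C6 (CH), C7 (alkylidene carbon), C8, C9, C10 (C(OH)CH3) and C11 (quaternary). The chain is C12–C24, with C16 the carbinol and C19 the CH(CH3). The target is 2Z,6R,10S,11S,14E,16S,17E,19S.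

**Assumption:** racemic 3,4-dimethylcyclohex-2-en-1-one is bought as a catalogue chemical. The (2S,6S) guanidine is taken to give the (S) alcohol; its antipode is used if the sense of induction is opposite.

## Route

Step 1
Reactants: 1 rac-3,4-dimethylcyclohex-2-en-1-one
Product: 3 (S)-4-hydroxy-3,4-dimethylcyclohex-2-en-1-one, via hydroperoxide 2 (not isolated)
Conditions: Cu(OTf)2 (5 mol %), (2S,6S)-2,6-di-tert-butyl-2,3,5,6-tetrahydro-1H-imidazo[1,2-a]imidazole (15 mol %), O2 (1 atm), DME, −20 °C; then PPh3 (1.1 equiv), 0 °C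
Reagents that add atoms: dioxygen, O=O
Why: Proposed new method: the guanidine-ligated divalent copper centre deprotonates 1 at C4 to the planar through-conjugated dienolate (this erases the stereocentre of racemic 1, so the process is stereoconvergent), then inner-sphere electron transfer and capture of O2 at the gamma carbon (the only site that restores the conjugated enone) occur inside the C2-symmetric pocket of the chiral guanidine, so one face is oxygenated, C10 is set as S and PPh3 reduces the hydroperoxide; the closest known reaction type is the racemic copper/tetramethylguanidine-catalysed vinylogous aerobic gamma-hydroxylation of unsaturated carbonyl compounds, for which no enantioselective version exists.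

Step 2
Reactants: 3 (S)-4-hydroxy-3,4-dimethylcyclohex-2-en-1-one
Product: 4 (S)-3,4-dimethyl-4-(triethylsilyloxy)cyclohex-2-en-1-one
Conditions: TESOTf (1.2 equiv), 2,6-lutidine (2 equiv), CH2Cl2, −78 → 0 °C
Reagents that add atoms: triethylsilyl triflate, CC[Si](CC)(CC)OS(=O)(=O)C(F)(F)F
Why: Silyl triflate/lutidine silylation works on hindered tertiary alcohols, does not touch C10, and installs the non-coordinating OTES group that directs step 3.

Step 3
Reactants: 4 (S)-3,4-dimethyl-4-(triethylsilyloxy)cyclohex-2-en-1-one; 5 5-bromo-2-methylpent-2-ene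
Product: 7 (3S,4S)-3,4-dimethyl-3-(4-methylpent-3-en-1-yl)-4-(triethylsilyloxy)-1-(trimethylsilyloxy)cyclohex-1-ene, via Grignard reagent 6 (not isolated)
Conditions: 5, Mg, THF, rt; then CuBr·SMe2 (10 mol %), HMPA (2 equiv), TMSCl (2 equiv), 4, THF, −78 → −40 °C
Reagents that add atoms: chlorotrimethylsilane, C[Si](C)(C)Cl
Why: This is the copper-catalysed, TMSCl/HMPA-accelerated conjugate addition of a Grignard reagent, the variant that tolerates beta,beta-disubstituted enones; axial attack anti to the pseudoaxial C10–OTES group (as with other 4-silyloxycyclohexenones) puts the chain trans to oxygen, sets quaternary C11 as S, and stores the enolate regiospecifically as its TMS ether.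

Step 4
Reactants: 7 (3S,4S)-3,4-dimethyl-3-(4-methylpent-3-en-1-yl)-4-(triethylsilyloxy)-1-(trimethylsilyloxy)cyclohex-1-ene
Product: 9 (2S,3S,4S)-2-allyl-3,4-dimethyl-3-(4-methylpent-3-en-1-yl)-4-(triethylsilyloxy)cyclohexan-1-one, via lithium enolate 8 (not isolated)
Conditions: MeLi (1.05 equiv), THF, 0 °C; DMPU, allyl iodide (3 equiv), −78 → −20 °C
Reagents that add atoms: allyl iodide, C=CCI
Why: MeLi releases the regiospecific lithium enolate from the silyl enol ether and allyl iodide alkylates it; stereoelectronically favoured axial attack anti to the neighbouring pseudoaxial homoprenyl chain gives the 2,3-trans ketone and sets C6, as in the classical conjugate addition/allylation of 3-methylcyclohexenone, and a minor C6 epimer is removed by chromatography.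

Step 5
Reactants: 9 (2S,3S,4S)-2-allyl-3,4-dimethyl-3-(4-methylpent-3-en-1-yl)-4-(triethylsilyloxy)cyclohexan-1-one
Product: 11 (2S,3S,4S)-2-(3-hydroxypropyl)-3,4-dimethyl-3-(4-methylpent-3-en-1-yl)-4-(triethylsilyloxy)cyclohexan-1-one, via pinacol boronate 10 (not isolated)
Conditions: HBpin (1.2 equiv), [Ir(cod)Cl]2 (1.5 mol %), dppm (3 mol %), CH2Cl2, rt; then NaBO3·4H2O, THF/H2O, rt
Reagents that add atoms: sodium perborate, [Na+].[O-]OB=O
Why: Iridium-catalysed anti-Markovnikov hydroboration with pinacolborane takes only the monosubstituted alkene and, unlike dialkylboranes, leaves the ketone and the trisubstituted alkene alone; the mild perborate oxidation then forms the C3–O bond without epimerising C6.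

Step 6
Reactants: 11 (2S,3S,4S)-2-(3-hydroxypropyl)-3,4-dimethyl-3-(4-methylpent-3-en-1-yl)-4-(triethylsilyloxy)cyclohexan-1-one
Product: 13 (2E)-5-[(1S,2S,6S)-6-(3-hydroxypropyl)-1,2-dimethyl-5-oxo-2-(triethylsilyloxy)cyclohexyl]-2-methylpent-2-enal, via allylic alcohol 12 (not isolated)
Conditions: SeO2 (0.3 equiv), t-BuOOH (3 equiv), salicylic acid (0.1 equiv), CH2Cl2, 0 °C → rt; filter; MnO2 (15 equiv), CH2Cl2, rt
Reagents that add atoms: tert-butyl hydroperoxide (oxygen relayed by the SeO2 catalyst), CC(C)(C)OO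
Why: The SeO2 allylic oxidation (ene reaction, then [2,3] shift) attacks only the electron-rich trisubstituted alkene and only its E-methyl group, so the C16–O bond forms with 14E geometry; MnO2 then converges the alcohol/aldehyde mixture on the enal without touching the saturated primary alcohol.

Step 7
Reactants: 14 (S)-(−)-citronellal
Product: 16 (S)-3,7-dimethyloct-6-en-1-yne, via enol nonaflate 15 (not isolated)
Conditions: n-C4F9SO2F (1.2 equiv), P2-Et phosphazene base (2.3 equiv), DMF, 0 °C → rt
Reagents that add atoms: none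
Why: One-pot enol nonaflate formation and elimination turns an enolisable aldehyde into the terminal alkyne of the same carbon count; the chiral-pool stereocentre (C19) is beta to the carbonyl and is not involved.

Step 8
Reactants: 13 (2E)-5-[(1S,2S,6S)-6-(3-hydroxypropyl)-1,2-dimethyl-5-oxo-2-(triethylsilyloxy)cyclohexyl]-2-methylpent-2-enal; 16 (S)-3,7-dimethyloct-6-en-1-yne
Product: 19 (2S,3S,4S)-3-[(3E,5S,6E,8S)-5-hydroxy-4,8,12-trimethyltrideca-3,6,11-trien-1-yl]-2-(3-hydroxypropyl)-3,4-dimethyl-4-(triethylsilyloxy)cyclohexan-1-one, via alkenylborane 17 (not isolated), via alkenylzinc 18 (not isolated)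
Conditions: 16 (1.6 equiv), Cy2BH (1.6 equiv), toluene, 0 °C → rt; Et2Zn (2.8 equiv), −78 °C; (−)-3-exo-morpholinoisoborneol (8 mol %), 13, −20 → 0 °C; H2O
Reagents that add atoms: none
Why: This is alkyne hydroboration, boron-to-zinc exchange and amino-alcohol-catalysed asymmetric alkenylzinc addition to an aldehyde: syn hydroboration fixes 17E, the ligand–zinc complex delivers the alkenyl group to the Si face of the enal (the sense that gives (S)-1-phenylpropanol from PhCHO and Et2Zn) to set C16 as S under catalyst control, the organozinc ignores the ketone, and the extra Et2Zn covers the free hydroxyl.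

Step 9
Reactants: 19 (2S,3S,4S)-3-[(3E,5S,6E,8S)-5-hydroxy-4,8,12-trimethyltrideca-3,6,11-trien-1-yl]-2-(3-hydroxypropyl)-3,4-dimethyl-4-(triethylsilyloxy)cyclohexan-1-one
Product: 20 the C3,C16-bis(tert-butyldimethylsilyl) ether of 19
Conditions: TBSCl (2.6 equiv), imidazole (5 equiv), DMF, 0 °C → rt
Reagents that add atoms: tert-butyldimethylsilyl chloride, CC(C)(C)[Si](C)(C)Cl
Why: Imidazole-promoted silylation protects the primary and the bis-allylic secondary alcohol in one operation under non-acidic conditions, so both survive the hexavalent chromium oxidant of step 11.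

Step 10
Reactants: 20 the C3,C16-bis(tert-butyldimethylsilyl) ether of 19
Product: 21 (1R,2S,3S,4S)-1-(prop-1-en-2-yl)cyclohexan-1-ol derived from 20 (tertiary allylic alcohol at C7)
Conditions: isopropenylmagnesium bromide (3 equiv), LaCl3·2LiCl (0.3 equiv), THF, 0 °C; H2O
Reagents that add atoms: isopropenylmagnesium bromide, CC(=C)[Mg]Br
Why: Lanthanide-promoted Grignard 1,2-addition suppresses enolisation of the hindered ketone, so C6 is kept; equatorial attack opposite the axial C11 methyl gives mainly the drawn C7 epimer, and both epimers converge because C7 becomes sp2 in step 11.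

Step 11
Reactants: 21 (1R,2S,3S,4S)-1-(prop-1-en-2-yl)cyclohexan-1-ol derived from 20
Product: 23 tris-silyl ether of the target (C3-OTBS, C16-OTBS, C10-OTES; 2Z enal), via primary allyl chromate 22 (not isolated)
Conditions: pyridinium chlorochromate [C5H5NH][CrO3Cl] (3 equiv), NaOAc, 4 Å sieves, CH2Cl2, rt
Reagents that add atoms: pyridinium chlorochromate, [O-][Cr](=O)(=O)Cl.c1cc[nH+]cc1
Why: In this Babler–Dauben oxidative transposition the tertiary chromate ester undergoes a suprafacial [3,3] shift that makes the new C1–O bond and the primary chromate collapses to the aldehyde; the C2 methyl avoids the substituted C6, so CH2O (later CHO) ends up cis to C6, and the 2Z enal is both the kinetic and the thermodynamic (least A(1,3) strain) product.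

Step 12
Reactants: 23 tris-silyl ether of the target
Product: 24 (2Z)-2-[(2R,3S,4S)-4-hydroxy-3-[(3E,5S,6E,8S)-5-hydroxy-4,8,12-trimethyltrideca-3,6,11-trien-1-yl]-2-(3-hydroxypropyl)-3,4-dimethylcyclohexylidene]propanal (target)
Conditions: HF·pyridine, excess pyridine, THF, 0 °C → rt
Reagents that add atoms: none
Why: Fluoride-driven cleavage of all three Si–O bonds with pyridine-buffered HF is mild enough for the bis-allylic alcohol and non-basic, so the enal geometry and the gamma stereocentre C6 are kept.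

## Compound list
1 | rac-3,4-dimethylcyclohex-2-en-1-one | CC1=CC(=O)CCC1C | starting material
2 | (S)-4-hydroperoxy-3,4-dimethylcyclohex-2-en-1-one | CC1=CC(=O)CC[C@]1(C)OO | intermediate
3 | (S)-4-hydroxy-3,4-dimethylcyclohex-2-en-1-one | CC1=CC(=O)CC[C@]1(C)O | intermediate
4 | (S)-3,4-dimethyl-4-(triethylsilyloxy)cyclohex-2-en-1-one | CC1=CC(=O)CC[C@]1(C)O[Si](CC)(CC)CC | intermediate
5 | 5-bromo-2-methylpent-2-ene | CC(C)=CCCBr | starting material
6 | (4-methylpent-3-en-1-yl)magnesium bromide | CC(C)=CCC[Mg]Br | intermediate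
7 | (3S,4S)-3,4-dimethyl-3-(4-methylpent-3-en-1-yl)-4-(triethylsilyloxy)-1-(trimethylsilyloxy)cyclohex-1-ene | CC(C)=CCC[C@@]1(C)C=C(O[Si](C)(C)C)CC[C@]1(C)O[Si](CC)(CC)CC | intermediate
8 | lithium (3S,4S)-3,4-dimethyl-3-(4-methylpent-3-en-1-yl)-4-(triethylsilyloxy)cyclohex-1-en-1-olate | [Li+].CC(C)=CCC[C@@]1(C)C=C([O-])CC[C@]1(C)O[Si](CC)(CC)CC | intermediate
9 | (2S,3S,4S)-2-allyl-3,4-dimethyl-3-(4-methylpent-3-en-1-yl)-4-(triethylsilyloxy)cyclohexan-1-one | CC(C)=CCC[C@@]1(C)[C@H](CC=C)C(=O)CC[C@]1(C)O[Si](CC)(CC)CC | intermediate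
10 | pinacol boronate of 9 (Bpin on C3) | CC(C)=CCC[C@@]1(C)[C@H](CCCB2OC(C)(C)C(C)(C)O2)C(=O)CC[C@]1(C)O[Si](CC)(CC)CC | intermediate
11 | (2S,3S,4S)-2-(3-hydroxypropyl)-3,4-dimethyl-3-(4-methylpent-3-en-1-yl)-4-(triethylsilyloxy)cyclohexan-1-one | CC(C)=CCC[C@@]1(C)[C@H](CCCO)C(=O)CC[C@]1(C)O[Si](CC)(CC)CC | intermediate
12 | (2S,3S,4S)-3-[(3E)-5-hydroxy-4-methylpent-3-en-1-yl]-2-(3-hydroxypropyl)-3,4-dimethyl-4-(triethylsilyloxy)cyclohexan-1-one | OC/C(C)=C/CC[C@@]1(C)[C@H](CCCO)C(=O)CC[C@]1(C)O[Si](CC)(CC)CC | intermediate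
13 | (2E)-5-[(1S,2S,6S)-6-(3-hydroxypropyl)-1,2-dimethyl-5-oxo-2-(triethylsilyloxy)cyclohexyl]-2-methylpent-2-enal | O=C/C(C)=C/CC[C@@]1(C)[C@H](CCCO)C(=O)CC[C@]1(C)O[Si](CC)(CC)CC | intermediate
14 | (S)-(−)-citronellal | CC(C)=CCC[C@H](C)CC=O | starting material
15 | (S)-3,7-dimethylocta-1,6-dien-1-yl nonafluorobutanesulfonate (E/Z mixture) | CC(C)=CCC[C@H](C)C=COS(=O)(=O)C(F)(F)C(F)(F)C(F)(F)C(F)(F)F | intermediate
16 | (S)-3,7-dimethyloct-6-en-1-yne | CC(C)=CCC[C@H](C)C#C | intermediate
17 | dicyclohexyl[(1E,3S)-3,7-dimethylocta-1,6-dien-1-yl]borane | CC(C)=CCC[C@H](C)/C=C/B(C1CCCCC1)C1CCCCC1 | intermediate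
18 | [(1E,3S)-3,7-dimethylocta-1,6-dien-1-yl](ethyl)zinc | CC(C)=CCC[C@H](C)/C=C/[Zn]CC | intermediate
19 | (2S,3S,4S)-3-[(3E,5S,6E,8S)-5-hydroxy-4,8,12-trimethyltrideca-3,6,11-trien-1-yl]-2-(3-hydroxypropyl)-3,4-dimethyl-4-(triethylsilyloxy)cyclohexan-1-one | CC(C)=CCC[C@H](C)/C=C/[C@H](O)/C(C)=C/CC[C@@]1(C)[C@H](CCCO)C(=O)CC[C@]1(C)O[Si](CC)(CC)CC | intermediate
20 | C3,C16-bis(tert-butyldimethylsilyl) ether of 19 | CC(C)=CCC[C@H](C)/C=C/[C@H](O[Si](C)(C)C(C)(C)C)/C(C)=C/CC[C@@]1(C)[C@H](CCCO[Si](C)(C)C(C)(C)C)C(=O)CC[C@]1(C)O[Si](CC)(CC)CC | intermediate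
21 | (1R,2S,3S,4S)-1-(prop-1-en-2-yl)cyclohexan-1-ol from 20 (C7 tertiary allylic alcohol, major epimer drawn) | CC(C)=CCC[C@H](C)/C=C/[C@H](O[Si](C)(C)C(C)(C)C)/C(C)=C/CC[C@@]1(C)[C@H](CCCO[Si](C)(C)C(C)(C)C)[C@@](O)(C(C)=C)CC[C@]1(C)O[Si](CC)(CC)CC | intermediate
22 | rearranged primary allyl hydrogen chromate (C1–O–Cr, 2Z alkene) | CC(C)=CCC[C@H](C)/C=C/[C@H](O[Si](C)(C)C(C)(C)C)/C(C)=C/CC[C@@]1(C)[C@H](CCCO[Si](C)(C)C(C)(C)C)/C(=C(/C)CO[Cr](=O)(=O)O)CC[C@]1(C)O[Si](CC)(CC)CC | intermediate
23 | tris-silyl ether of the target (C3-OTBS, C16-OTBS, C10-OTES; 2Z,6R,10S,11S,14E,16S,17E,19S) | CC(C)=CCC[C@H](C)/C=C/[C@H](O[Si](C)(C)C(C)(C)C)/C(C)=C/CC[C@@]1(C)[C@H](CCCO[Si](C)(C)C(C)(C)C)/C(=C(/C)C=O)CC[C@]1(C)O[Si](CC)(CC)CC | intermediate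
24 | (2Z)-2-[(2R,3S,4S)-4-hydroxy-3-[(3E,5S,6E,8S)-5-hydroxy-4,8,12-trimethyltrideca-3,6,11-trien-1-yl]-2-(3-hydroxypropyl)-3,4-dimethylcyclohexylidene]propanal | CC(C)=CCC[C@H](C)/C=C/[C@H](O)/C(C)=C/CC[C@@]1(C)[C@H](CCCO)/C(=C(/C)C=O)CC[C@]1(C)O | target

## Step count and risks
Total step count: 12. Longest linear sequence: 11 (steps 1–6 and 8–12; step 7 is the side branch).

**Step 1, the new hydroxylation.** It may give low ee through guanidine-only background autoxidation, or it may oxygenate at the alpha or alpha-prime carbon. The fallback uses only known chemistry, sets out from 1 and comes back at 3. Compound 1 is oxidised with air under the achiral Cu(OTf)2/1,1,3,3-tetramethylguanidine system to racemic 4-hydroperoxy-3,4-dimethylcyclohex-2-en-1-one F1. PPh3 reduces this to racemic 4-hydroxy-3,4-dimethylcyclohex-2-en-1-one F2. Preparative chiral supercritical-fluid chromatography on an amylose tris(3,5-dimethylphenylcarbamate) phase then separates 3 from (R)-4-hydroxy-3,4-dimethylcyclohex-2-en-1-one F3. Asymmetric catalysis is thereby replaced by resolution.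

**Step 3, the conjugate addition.** It creates a quaternary carbon next to a fully substituted carbon and may stall or turn into 1,2-addition. The fallback sets out from 4 and comes back at 7. The hindered C11–C12 bond is made with a small sp2 nucleophile (vinylmagnesium bromide, CuBr·SMe2, TMSCl, HMPA), giving (3S,4S)-3,4-dimethyl-4-(triethylsilyloxy)-1-(trimethylsilyloxy)-3-vinylcyclohex-1-ene F4. 9-BBN hydroborates the vinyl group to the B-alkyl-9-borabicyclo[3.3.1]nonane F5. A B-alkyl Suzuki coupling with 1-bromo-2-methylprop-1-ene (PdCl2(dppf), anhydrous K3PO4, DMF, 50 °C) then attaches the rest of the chain at the unhindered C13 and delivers 7.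

**Step 11, the oxidative transposition.** Chromate ester formation may be slow at the crowded tertiary alcohol, elimination to dienes may compete, or E/Z mixtures may form. The fallback is redox-neutral, sets out from 20 and comes back at 23. Prop-1-en-2-yllithium carrying a 1-ethoxy group (from 2-bromo-1-ethoxyprop-1-ene and t-BuLi) adds to ketone 20 and gives the 1-(1-ethoxyprop-1-en-2-yl)cyclohexan-1-ol F6. On oxalic-acid-doped wet silica gel in CH2Cl2, F6 ionises with enol ether assistance and hydrolyses directly to enal 23. No oxidant is involved, and the acid equilibrates the alkene to the 2Z isomer.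

Further compounds
F1 | step 1 | rac-4-hydroperoxy-3,4-dimethylcyclohex-2-en-1-one | CC1=CC(=O)CCC1(C)OO
F2 | step 1 | rac-4-hydroxy-3,4-dimethylcyclohex-2-en-1-one | CC1=CC(=O)CCC1(C)O
F3 | step 1 | (R)-4-hydroxy-3,4-dimethylcyclohex-2-en-1-one | CC1=CC(=O)CC[C@@]1(C)O
F4 | step 3 | (3S,4S)-3,4-dimethyl-4-(triethylsilyloxy)-1-(trimethylsilyloxy)-3-vinylcyclohex-1-ene | C=C[C@@]1(C)C=C(O[Si](C)(C)C)CC[C@]1(C)O[Si](CC)(CC)CC
F5 | step 3 | 9-{2-[(1S,6S)-1,6-dimethyl-6-(triethylsilyloxy)-3-(trimethylsilyloxy)cyclohex-2-en-1-yl]ethyl}-9-borabicyclo[3.3.1]nonane | C1CCC2CCCC1B2CC[C@@]3(C)C=C(O[Si](C)(C)C)CC[C@]3(C)O[Si](CC)(CC)CC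
F6 | step 11 | 1-(1-ethoxyprop-1-en-2-yl)cyclohexan-1-ol from 20 (C7 and enol ether geometry not defined) | CC(C)=CCC[C@H](C)/C=C/[C@H](O[Si](C)(C)C(C)(C)C)/C(C)=C/CC[C@@]1(C)[C@H](CCCO[Si](C)(C)C(C)(C)C)C(O)(C(C)=COCC)CC[C@]1(C)O[Si](CC)(CC)CC
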